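Start from the charges and leave the clock for later: I asked first where product had to stop in the flask at 0.24 M.

| flask | solid substrate | coupling partner | remark | time |
|---|---|---|---|---|
| west | 0.12 M | 0.80 equiv | run made earlier |  |
| south-east | 0.18 M | 0.80 equiv | run made earlier |  |
| flask | 0.24 M | 0.800 equiv |  | 2.5 min |

| run | time / min | product / % | starting material / % | solid substrate / % |
|---|---|---|---|---|
| west | 0.333 | 0 | 15 | 81 |
| west | 0.667 | 1 | 22 | 78 |
| west | 1.00 | 7 | 16 | 76 |
| west | 1.33 | 27 | 9 | 63 |
| west | 2.00 | 66 | 12 | 25 |
| west | 2.50 | 80 | 14 | 3 |
| south-east | 0.167 | 1 | 8 | 95 |
| south-east | 0.417 | 0 | 13 | 90 |
| south-east | 0.667 | 4 | 10 | 91 |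
| south-east | 1.00 | 21 | 6 | 78 |
| south-east | 1.50 | 47 | 2 | 49 |
| south-east | 2.00 | 67 | 3 | 24 |
| south-east | 2.50 | 77 | 12 | 13 |

(readings scatter by 2 percentage points)

- solid, in amounts per volume of the solution: solid substrate
- at the start none of the solid substrate is in solution
- starting material means what is dissolved; the solid is not counted in it

* how much product there is at 2.5 min, in percent of the solid substrate charged
* how much starting material there is at 2.5 min, in percent of the solid substrate charged

The coupling partner stood at 0.800 of the solid substrate charged, so as limiting reagent it capped product at that fraction. The readings at 2.50 min lay near the cap, 80% in the west run and 77% in the south-east run.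

Would the flask arrive in time? At 2.00 min the south-east run read 67% and the west run 66%, a ratio of 1.02 although the loading differed by a factor of 1.50. So I put the flask just under the cap.

What, then, stood dissolved? The highest readings of starting material were 22% in the west run and 13% in the south-east run, each a single reading with its scatter. Scaled by loading and averaged, they gave 10.4% for the flask. I called this the ceiling fraction, the share of the charge that the solution holds at saturation. The partner could not take 20.0% of the charge, and the ceiling was about half of that. In the south-east run starting material read 3% at 2.00 min and 12% at 2.50 min, as its product neared the cap, so I committed to starting material in the flask below the ceiling and climbing.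

The forecast gave 76% and 7%, saying: “Once the partner runs out, starting material climbs back towards saturation”.

The flask gave 78.8% of product and 5.92% of starting material.

    starting material + coupling partner + released group → product + 2 released group (k = 52.0 M⁻² s⁻¹)
    starting material + coupling partner → product + released group (k = 0.00200 M⁻¹ s⁻¹)
    solid substrate ⇌ starting material, rate k3*(cs3 - [starting material]) while solid is left; crystals form when [starting material] > cs3 (solubility = 25.0 mM, k = 0.0820 s⁻¹)

Both forecast values held, and the starting material stood at 0.569 of the ceiling fraction. At 2.50 min the flask kept 1.5% of its partner, and starting material was being made faster than it was used up, each step taken net, by a factor of 2.15. With dissolved starting material at the ceiling, the share of this flask that the partner could not take left 9.60% for the solid by my reckoning. The same flask left until 6.0 min held 10.4% of starting material and 9.58% of solid substrate.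

Readings and results are simulated with made-up constants.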